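**Retrosynthetic overview**

1. Target 29 ← acidolysis of di-tert-butyl ester 28 ← acylation of the 6β-alcohol 25 with trienoic acid 26 ← α-face reduction of C6 ketone 24 ← imide-to-ester exchange and enol ether hydrolysis of cycloadduct 20.
2. Feature (drimane numbering; ring A = C1–C5 and C10, ring B = C5–C10): ring B has the pattern of a 2-silyloxydiene C5=C6–C7=C8 (oxygen on C6, carboxyl carbon C12 on C8) added across a C9=C10 enoyl unit (carboxyl carbon C11 on C9, methyl on C10). C1–C4 of ring A, with the gem-dimethyl carbon C4, is the four-carbon tether from C10 to C5.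
3. Key disconnection: C5–C10 and C8–C9, formed in one intramolecular Diels–Alder (double Michael) reaction of trienimide 19 under a chiral divalent copper bis(oxazoline) complex. Rings A and B close together from an acyclic chain.
4. 19 ← silyl dienol ether of 4-oxo-enoate 18 ← aldol condensation of methyl ketone 13 with tert-butyl glyoxylate 14. The E enimide ← B-alkyl Suzuki coupling of alkene 4 (Sakurai allylation of mesityl oxide) with E enol triflate 6.

Key step: step 10

Assumption: the target SMILES reads as 5α-H, 6β-acyloxy, 8β- and 9β-carboxyl, 10β-methyl, that is (5S,6R,8S,9S,10S) in drimane numbering; the facial sense of the copper complex is taken from its square-planar chelate model, and the antipodal ligand would be used if that model proved wrong.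

**Route**

Step 1
Reactants: 1 mesityl oxide (4-methylpent-3-en-2-one); 2 allyltrimethylsilane
Product: 3 4,4-dimethylhept-6-en-2-one
Conditions: TiCl4 (1.1 equiv), CH2Cl2, -78 °C; then H2O
Reagents that add atoms: none
Why: Hosomi–Sakurai conjugate allylation, in which TiCl4 activates the enone and the allylsilane adds at the β,β-dimethyl carbon with loss of silicon, which sets the quaternary C4 and leaves a terminal alkene as the handle for C1.

Step 2
Reactants: 3 4,4-dimethylhept-6-en-2-one
Product: 4 2-(2,2-dimethylpent-4-en-1-yl)-2-methyl-1,3-dioxolane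
Conditions: ethylene glycol, TsOH·H2O (cat.), benzene, reflux, Dean–Stark trap
Reagents that add atoms: ethylene glycol, OCCO
Why: acid-catalysed ketalisation with azeotropic removal of water masks the C6 ketone against 9-BBN and hydroxide in steps 4 and 5, and the isolated terminal alkene is inert.

Step 3
Reactants: 5 ethyl acetoacetate
Product: 6 ethyl (2E)-3-(trifluoromethylsulfonyloxy)but-2-enoate
Conditions: Tf2O, aq. Me4NOH, hexane, 5–10 °C
Reagents that add atoms: trifluoromethanesulfonic anhydride, O=S(=O)(OS(=O)(=O)C(F)(F)F)C(F)(F)F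
Why: O-sulfonylation of the acetoacetate enolate, which with the non-chelating tetramethylammonium counter-ion reacts from its extended form, so that the triflate should end trans to the ester (E), the geometry later carried into C9=C10.

Step 4
Reactants: 4 2-(2,2-dimethylpent-4-en-1-yl)-2-methyl-1,3-dioxolane; 6 ethyl (2E)-3-(trifluoromethylsulfonyloxy)but-2-enoate
Product: 8 ethyl (2E)-3,7,7-trimethyl-8-(2-methyl-1,3-dioxolan-2-yl)oct-2-enoate, via alkylborane 7 (not isolated)
Conditions: 9-BBN, THF, 0 °C to rt; then 6, PdCl2(dppf) (5 mol %), K3PO4 (3 M aq), DMF, rt to 50 °C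
Reagents that add atoms: none
Why: anti-Markovnikov hydroboration of the terminal alkene followed by B-alkyl Suzuki–Miyaura coupling with the enol triflate, which proceeds with retention of alkene geometry, so that C1 ends trans and the methyl cis to the ester (E).

Step 5
Reactants: 8 ethyl (2E)-3,7,7-trimethyl-8-(2-methyl-1,3-dioxolan-2-yl)oct-2-enoate
Product: 10 (2E)-3,7,7-trimethyl-9-oxodec-2-enoic acid, via lithium carboxylate 9 (not isolated)
Conditions: LiOH, THF/MeOH/H2O, 55 °C; then 2 M HCl to pH 1, rt
Reagents that add atoms: lithium hydroxide, [Li+].[OH-]; water, O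
Why: saponification of the hindered enoate (the ketal is stable to base) followed by acidification, which hydrolyses the dioxolane, while the conjugated E alkene is not touched.

Step 6
Reactants: 10 (2E)-3,7,7-trimethyl-9-oxodec-2-enoic acid; 11 1,3-oxazolidin-2-one
Product: 13 3-[(2E)-3,7,7-trimethyl-9-oxodec-2-enoyl]-1,3-oxazolidin-2-one, via mixed pivalic anhydride 12 (not isolated)
Conditions: PivCl, Et3N, THF, -20 °C; then LiCl, 11, rt
Reagents that add atoms: none
Why: mixed-anhydride N-acylation, in which the oxazolidinone (activated by LiCl/Et3N) attacks the less hindered enoyl carbonyl of the pivalic anhydride and the methyl ketone is left alone.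

Step 7
Reactants: 13 3-[(2E)-3,7,7-trimethyl-9-oxodec-2-enoyl]-1,3-oxazolidin-2-one; 14 tert-butyl glyoxylate
Product: 16 tert-butyl (10E)-2-hydroxy-6,6,10-trimethyl-4,12-dioxo-12-(2-oxo-1,3-oxazolidin-3-yl)dodec-10-enoate (racemic at C2), via boron enolate 15 (not isolated)
Conditions: (c-C6H11)2BCl, Et3N, Et2O, 0 °C; then 14, -78 °C; pH 7 buffer, MeOH, 30% H2O2, 0 °C
Reagents that add atoms: none
Why: boron-mediated aldol addition, in which the dialkylboron chloride/amine pair enolises the methyl ketone on its methyl side (the other α-carbon, C5, is neopentyl) without touching the enimide, and the enolate adds to the reactive glyoxylate aldehyde; the new carbinol centre is removed in step 8.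

Step 8
Reactants: 16 tert-butyl (10E)-2-hydroxy-6,6,10-trimethyl-4,12-dioxo-12-(2-oxo-1,3-oxazolidin-3-yl)dodec-10-enoate
Product: 18 tert-butyl (2E,10E)-6,6,10-trimethyl-4,12-dioxo-12-(2-oxo-1,3-oxazolidin-3-yl)dodeca-2,10-dienoate, via mesylate 17 (not isolated)
Conditions: MsCl, Et3N, CH2Cl2, 0 °C to rt
Reagents that add atoms: none
Why: mesylation and E1cB elimination of the β-sulfonyloxy ketone should give the conjugated 4-oxo-2-enoate with the thermodynamically preferred E geometry at C7=C8.

Step 9
Reactants: 18 tert-butyl (2E,10E)-6,6,10-trimethyl-4,12-dioxo-12-(2-oxo-1,3-oxazolidin-3-yl)dodeca-2,10-dienoate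
Product: 19 tert-butyl (2E,4Z,10E)-4-(tert-butyldimethylsilyloxy)-6,6,10-trimethyl-12-oxo-12-(2-oxo-1,3-oxazolidin-3-yl)dodeca-2,4,10-trienoate
Conditions: TBSOTf (1.1 equiv), Et3N, CH2Cl2, -78 °C; cold NaHCO3 work-up, Et3N-deactivated silica
Reagents that add atoms: tert-butyldimethylsilyl trifluoromethanesulfonate, CC(C)(C)[Si](C)(C)OS(=O)(=O)C(F)(F)F
Why: soft enolisation (silyl triflate/amine) of the enone, whose only enolisable position is C5; the Z enol ether (C4 trans to C7) is expected because the tert-alkyl group avoids 1,3-allylic strain with the vinyl branch, and low temperature with only a slight excess of triflate keeps the enimide from reacting early.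

Step 10
Reactants: 19 tert-butyl (2E,4Z,10E)-4-(tert-butyldimethylsilyloxy)-6,6,10-trimethyl-12-oxo-12-(2-oxo-1,3-oxazolidin-3-yl)dodeca-2,4,10-trienoate
Product: 20 tert-butyl (1S,2S,4aS,8aS)-4-(tert-butyldimethylsilyloxy)-5,5,8a-trimethyl-1-(2-oxo-1,3-oxazolidine-3-carbonyl)-1,2,4a,5,6,7,8,8a-octahydronaphthalene-2-carboxylate (drimane numbering: C6=C7 silyl enol ether, 5α-H, 8β-ester, 9β-imide, 10β-methyl)
Conditions: [Cu(L)](SbF6)2 (15 mol %; L = 2,2'-(propane-2,2-diyl)bis[(4R)-4-tert-butyl-4,5-dihydro-1,3-oxazole], made from CuCl2, L and AgSbF6), anhydrous CH2Cl2, 25 °C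
Reagents that add atoms: none
Why: Proposed new method: the cationic divalent copper bis(oxazoline) complex binds both imide carbonyls in a square-planar chelate and lowers the LUMO of the C9=C10 enoyl unit, so that the nucleophilic C5 terminus of the 2-silyloxydiene adds to C10 and C8 closes onto C9, either as an asynchronous [4+2] cycloaddition or as two Michael additions through a silyloxocarbenium/copper enolate pair; the closest known reactions are copper bis(oxazoline)-catalysed intramolecular Diels–Alder reactions of trienimides and Lewis-acid-promoted intramolecular double Michael reactions of silyl dienol ethers, neither shown with a β,β-disubstituted enimide. Ring B forms as the cyclohexene of the [4+2] event (6-endo-trig closure of C9 on C8 in the stepwise picture), and ring A forms through the C1–C4 tether as a type 1 intramolecular cycloaddition (6-exo-trig attack of C5 on C10). The E enimide holds the C10 methyl cis to C11 and suprafacial addition keeps them cis (10β-methyl, 9β-acyl); the imide-endo transition state with the tether exo gives the trans ring fusion (5α-H); the E C7=C8 bond places the C12 ester on the outside of the diene, so that it ends cis to C4 (8β). The absolute configuration comes from the catalyst: in the s-cis chelate of the (R,R) ligand the tert-butyl group beside the acyl oxygen covers the Re face of C9, so the diene should add to the Si face of C9, as the target requires. The step needs bond formation at a hindered, doubly β-substituted acceptor to outrun desilylation, and endo over exo closure; the high HOMO of the silyloxydiene, the four-carbon tether with its gem-dimethyl group and the two-point binding of the imide are what should secure this.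

Step 11
Reactants: 20 cycloadduct (silyl enol ether imide)
Product: 23 (1S,2S,4aS,8aS)-2-(tert-butoxycarbonyl)-5,5,8a-trimethyl-4-oxodecahydronaphthalene-1-carboxylic acid, via lithium percarboxylate 21 (not isolated), via lithium carboxylate 22 (not isolated)
Conditions: LiOH, 30% H2O2, THF/H2O (3:1), 0 °C; Na2SO3; then 1 M HCl, THF, rt
Reagents that add atoms: hydrogen peroxide, OO
Why: perhydrolysis of the N-acyl oxazolidinone by lithium hydroperoxide at the exocyclic carbonyl while the silyl enol ether still masks C6 (so no C7 enolate can open the ring by retro-Michael reaction or epimerise C8), then sulfite reduction of the peracid and acid hydrolysis of the enol ether, in which protonation at C7 creates no stereocentre and the tert-butyl ester survives dilute aqueous acid.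

Step 12
Reactants: 23 keto acid
Product: 24 di-tert-butyl (1S,2S,4aS,8aS)-5,5,8a-trimethyl-4-oxodecahydronaphthalene-1,2-dicarboxylate
Conditions: tert-butyl 2,2,2-trichloroacetimidate, BF3·OEt2 (cat.), CH2Cl2/cyclohexane, rt
Reagents that add atoms: tert-butyl 2,2,2-trichloroacetimidate, CC(C)(C)OC(=N)C(Cl)(Cl)Cl
Why: acid-catalysed O-alkylation of the carboxylic acid by the trichloroacetimidate (tert-butyl cation transfer), which does not depend on access to the hindered C11 carbonyl and needs no base, so the axial C8 ester centre is not epimerised.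

Step 13
Reactants: 24 di-tert-butyl keto diester
Product: 25 di-tert-butyl (1S,2S,4R,4aS,8aS)-4-hydroxy-5,5,8a-trimethyldecahydronaphthalene-1,2-dicarboxylate (6β-alcohol)
Conditions: NaBH4, MeOH/THF, -40 to -20 °C; pH 7 phosphate buffer
Reagents that add atoms: none
Why: borohydride reduction of the C6 ketone from the α face, because the β face is blocked by the axial C10 and 4β methyl groups and the axial 8β ester, which should give the axial 6β alcohol (6R); low temperature and a buffered quench keep the alkoxide from lactonising onto the syn-axial C12 tert-butyl ester.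

Step 14
Reactants: 25 6β-alcohol; 26 (2E,4E,6E)-octa-2,4,6-trienoic acid
Product: 28 di-tert-butyl (1S,2S,4R,4aS,8aS)-5,5,8a-trimethyl-4-[(2E,4E,6E)-octa-2,4,6-trienoyloxy]decahydronaphthalene-1,2-dicarboxylate, via mixed anhydride 27 (not isolated)
Conditions: 26, 2,4,6-trichlorobenzoyl chloride, Et3N, THF, rt; then 25, DMAP, toluene, rt to 60 °C, dark
Reagents that add atoms: none
Why: Yamaguchi esterification, in which DMAP converts the mixed anhydride (aroyl carbonyl shielded by two ortho chlorines) into a trienoyl pyridinium species reactive enough for the hindered axial alcohol; O-acylation retains the C6 configuration and the amine conditions do not enolise C8.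

Step 15
Reactants: 28 trienoate di-tert-butyl ester
Product: 29 (1S,2S,4R,4aS,8aS)-5,5,8a-trimethyl-4-[(2E,4E,6E)-octa-2,4,6-trienoyloxy]decahydronaphthalene-1,2-dicarboxylic acid (CNP0462207.1)
Conditions: CF3CO2H/CH2Cl2 (1:3), 0 °C to rt, dark
Reagents that add atoms: none
Why: acidolysis of both tert-butyl esters with loss of isobutene, under which the secondary trienoate ester and all five stereocentres should stay untouched.

**Compound list**

1 | mesityl oxide | CC(=O)C=C(C)C | starting material
2 | allyltrimethylsilane | C=CC[Si](C)(C)C | starting material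
3 | 4,4-dimethylhept-6-en-2-one | CC(=O)CC(C)(C)CC=C | intermediate
4 | 2-(2,2-dimethylpent-4-en-1-yl)-2-methyl-1,3-dioxolane | CC1(CC(C)(C)CC=C)OCCO1 | intermediate
5 | ethyl acetoacetate | CCOC(=O)CC(C)=O | starting material
6 | ethyl (2E)-3-(trifluoromethylsulfonyloxy)but-2-enoate | CCOC(=O)/C=C(\C)OS(=O)(=O)C(F)(F)F | intermediate
7 | 9-[4,4-dimethyl-5-(2-methyl-1,3-dioxolan-2-yl)pentyl]-9-borabicyclo[3.3.1]nonane | CC1(CC(C)(C)CCCB2C3CCCC2CCC3)OCCO1 | intermediate (not isolated)
8 | ethyl (2E)-3,7,7-trimethyl-8-(2-methyl-1,3-dioxolan-2-yl)oct-2-enoate | CCOC(=O)/C=C(\C)CCCC(C)(C)CC1(C)OCCO1 | intermediate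
9 | lithium (2E)-3,7,7-trimethyl-8-(2-methyl-1,3-dioxolan-2-yl)oct-2-enoate | [Li+].[O-]C(=O)/C=C(\C)CCCC(C)(C)CC1(C)OCCO1 | intermediate (not isolated)
10 | (2E)-3,7,7-trimethyl-9-oxodec-2-enoic acid | OC(=O)/C=C(\C)CCCC(C)(C)CC(C)=O | intermediate
11 | 1,3-oxazolidin-2-one | O=C1NCCO1 | starting material
12 | (2E)-3,7,7-trimethyl-9-oxodec-2-enoic pivalic anhydride | CC(C)(C)C(=O)OC(=O)/C=C(\C)CCCC(C)(C)CC(C)=O | intermediate (not isolated)
13 | 3-[(2E)-3,7,7-trimethyl-9-oxodec-2-enoyl]-1,3-oxazolidin-2-one | O=C(N1CCOC1=O)/C=C(\C)CCCC(C)(C)CC(C)=O | intermediate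
14 | tert-butyl glyoxylate | O=CC(=O)OC(C)(C)C | starting material
15 | 3-[(2E)-9-(dicyclohexylboryloxy)-3,7,7-trimethyldeca-2,9-dienoyl]-1,3-oxazolidin-2-one | C=C(OB(C1CCCCC1)C1CCCCC1)CC(C)(C)CCC/C(C)=C/C(=O)N1CCOC1=O | intermediate (not isolated)
16 | tert-butyl (10E)-2-hydroxy-6,6,10-trimethyl-4,12-dioxo-12-(2-oxo-1,3-oxazolidin-3-yl)dodec-10-enoate, racemic at C2 | CC(C)(C)OC(=O)C(O)CC(=O)CC(C)(C)CCC/C(C)=C/C(=O)N1CCOC1=O | intermediate
17 | 2-O-methanesulfonate of 16 | CC(C)(C)OC(=O)C(OS(C)(=O)=O)CC(=O)CC(C)(C)CCC/C(C)=C/C(=O)N1CCOC1=O | intermediate (not isolated)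
18 | tert-butyl (2E,10E)-6,6,10-trimethyl-4,12-dioxo-12-(2-oxo-1,3-oxazolidin-3-yl)dodeca-2,10-dienoate | CC(C)(C)OC(=O)/C=C/C(=O)CC(C)(C)CCC/C(C)=C/C(=O)N1CCOC1=O | intermediate
19 | tert-butyl (2E,4Z,10E)-4-(tert-butyldimethylsilyloxy)-6,6,10-trimethyl-12-oxo-12-(2-oxo-1,3-oxazolidin-3-yl)dodeca-2,4,10-trienoate | O=C(N1CCOC1=O)/C=C(\C)CCCC(C)(C)/C=C(O[Si](C)(C)C(C)(C)C)/C=C/C(=O)OC(C)(C)C | intermediate
20 | tert-butyl (1S,2S,4aS,8aS)-4-(tert-butyldimethylsilyloxy)-5,5,8a-trimethyl-1-(2-oxo-1,3-oxazolidine-3-carbonyl)-1,2,4a,5,6,7,8,8a-octahydronaphthalene-2-carboxylate | CC(C)(C)[Si](C)(C)OC1=C[C@H](C(=O)OC(C)(C)C)[C@H](C(=O)N3CCOC3=O)[C@@]2(C)CCCC(C)(C)[C@H]12 | intermediate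
21 | lithium peroxycarboxylate of the C11 acid, silyl enol ether intact | CC(C)(C)[Si](C)(C)OC1=C[C@H](C(=O)OC(C)(C)C)[C@H](C(=O)O[O-])[C@@]2(C)CCCC(C)(C)[C@H]12.[Li+] | intermediate (not isolated)
22 | lithium carboxylate of the C11 acid, silyl enol ether intact | CC(C)(C)[Si](C)(C)OC1=C[C@H](C(=O)OC(C)(C)C)[C@H](C(=O)[O-])[C@@]2(C)CCCC(C)(C)[C@H]12.[Li+] | intermediate (not isolated)
23 | (1S,2S,4aS,8aS)-2-(tert-butoxycarbonyl)-5,5,8a-trimethyl-4-oxodecahydronaphthalene-1-carboxylic acid | O=C1C[C@H](C(=O)OC(C)(C)C)[C@H](C(=O)O)[C@@]2(C)CCCC(C)(C)[C@H]12 | intermediate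
24 | di-tert-butyl (1S,2S,4aS,8aS)-5,5,8a-trimethyl-4-oxodecahydronaphthalene-1,2-dicarboxylate | O=C1C[C@H](C(=O)OC(C)(C)C)[C@H](C(=O)OC(C)(C)C)[C@@]2(C)CCCC(C)(C)[C@H]12 | intermediate
25 | di-tert-butyl (1S,2S,4R,4aS,8aS)-4-hydroxy-5,5,8a-trimethyldecahydronaphthalene-1,2-dicarboxylate | O[C@@H]1C[C@H](C(=O)OC(C)(C)C)[C@H](C(=O)OC(C)(C)C)[C@@]2(C)CCCC(C)(C)[C@H]12 | intermediate
26 | (2E,4E,6E)-octa-2,4,6-trienoic acid | C/C=C/C=C/C=C/C(=O)O | starting material
27 | (2E,4E,6E)-octa-2,4,6-trienoic 2,4,6-trichlorobenzoic anhydride | C/C=C/C=C/C=C/C(=O)OC(=O)c1c(Cl)cc(Cl)cc1Cl | intermediate (not isolated)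
28 | di-tert-butyl (1S,2S,4R,4aS,8aS)-5,5,8a-trimethyl-4-[(2E,4E,6E)-octa-2,4,6-trienoyloxy]decahydronaphthalene-1,2-dicarboxylate | C/C=C/C=C/C=C/C(=O)O[C@@H]1C[C@H](C(=O)OC(C)(C)C)[C@H](C(=O)OC(C)(C)C)[C@@]2(C)CCCC(C)(C)[C@H]12 | intermediate
29 | (1S,2S,4R,4aS,8aS)-5,5,8a-trimethyl-4-[(2E,4E,6E)-octa-2,4,6-trienoyloxy]decahydronaphthalene-1,2-dicarboxylic acid | C/C=C/C=C/C=C/C(=O)O[C@@H]1C[C@H](C(=O)O)[C@H](C(=O)O)[C@@]2(C)CCCC(C)(C)[C@H]12 | target

**Step count**

Total: 15 steps. Longest linear sequence: 14 steps (steps 1, 2 and 4–15, from mesityl oxide); step 3 is a one-step side branch.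

**Steps most likely to fail**

1. Step 10. The catalyst may not turn over, because the C10 methyl group that lies cis to the imide collides with the ligand in the planar chelate. The silyl group may also be lost (protodesilylation, or a first Michael addition not followed by ring closure) faster than the hindered C5–C10 bond forms, and facial discrimination may be poor. Fallback with known chemistry (auxiliary control and a stoichiometric aluminium Lewis acid, the established way to drive intramolecular Diels–Alder reactions of trienimides): it sets out from acid 10. The mixed anhydride 12 is used to acylate (S)-4-benzyl-1,3-oxazolidin-2-one (LiCl, Et3N), which gives (4S)-4-benzyl-3-[(2E)-3,7,7-trimethyl-9-oxodec-2-enoyl]-1,3-oxazolidin-2-one F1. The chemistry of steps 7 to 9 is then repeated: the dicyclohexylboron enolate F2 adds to 14 to give the aldol adduct F3, the mesylate F4 eliminates to the 4-oxo-2-enoate F5, and TBSOTf/Et3N gives the Z silyl dienol ether F6. Me2AlCl (1.5 equiv, CH2Cl2, -30 °C) forms the cationic aluminium chelate of the imide; the benzyl group covers the Re face of C9, so the diene adds endo to the Si face and should give the auxiliary-bearing cycloadduct F7 with the same ring configuration as 20. LiOH/H2O2, sulfite and aqueous HCl as in step 11 release the auxiliary and pass through 21 and 22, so that the route is rejoined at 23.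

2. Step 14. Acyl transfer to the shielded axial hydroxyl (syn-axial to two methyl groups and the C12 ester) may be slower than γ-deprotonation of the activated trienoyl unit (vinylketene formation, deconjugation, oligomerisation) or than attack of the hydroxyl on the neighbouring C12 ester (lactonisation). Fallback: it sets out from alcohol 25 and builds the triene after attaching a small acyl group. Bromoacetyl bromide and pyridine (CH2Cl2, 0 °C) give the 6β-bromoacetate F8; an Arbuzov reaction with P(OEt)3 (100 °C) gives the 6β-(diethoxyphosphoryl)acetate F9; a Horner–Wadsworth–Emmons reaction with (2E,4E)-hexa-2,4-dienal (LiCl, DBU, MeCN) then forms the new E C=C bond and rejoins the route at 28.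

3. Step 11. Hydroperoxide may attack the ring carbonyl of the oxazolidinone (ring opening) instead of the buried C11 carbonyl, or the silyl enol ether may be lost early under base, followed by C8 epimerisation or retro-Michael opening. Fallback: it sets out from 20 and uses a smaller, softer nucleophile. LiSEt (EtSH, n-BuLi, THF, 0 °C) transacylates the imide to the S-ethyl thioester F10. Silver trifluoroacetate (monovalent silver) in wet THF with Na2HPO4 hydrolyses the thioester to the free C11 acid silyl enol ether F11, and 1 M HCl then cleaves the enol ether, so that the route is rejoined at 23.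

**Further compounds**

F1 | step 10 | (4S)-4-benzyl-3-[(2E)-3,7,7-trimethyl-9-oxodec-2-enoyl]-1,3-oxazolidin-2-one | O=C(N1[C@@H](Cc2ccccc2)COC1=O)/C=C(\C)CCCC(C)(C)CC(C)=O
F2 | step 10 | dicyclohexylboron enolate of F1 | C=C(OB(C1CCCCC1)C1CCCCC1)CC(C)(C)CCC/C(C)=C/C(=O)N1[C@@H](Cc2ccccc2)COC1=O
F3 | step 10 | tert-butyl (10E)-12-[(4S)-4-benzyl-2-oxo-1,3-oxazolidin-3-yl]-2-hydroxy-6,6,10-trimethyl-4,12-dioxododec-10-enoate | CC(C)(C)OC(=O)C(O)CC(=O)CC(C)(C)CCC/C(C)=C/C(=O)N1[C@@H](Cc2ccccc2)COC1=O
F4 | step 10 | 2-O-methanesulfonate of F3 | CC(C)(C)OC(=O)C(OS(C)(=O)=O)CC(=O)CC(C)(C)CCC/C(C)=C/C(=O)N1[C@@H](Cc2ccccc2)COC1=O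
F5 | step 10 | tert-butyl (2E,10E)-12-[(4S)-4-benzyl-2-oxo-1,3-oxazolidin-3-yl]-6,6,10-trimethyl-4,12-dioxododeca-2,10-dienoate | CC(C)(C)OC(=O)/C=C/C(=O)CC(C)(C)CCC/C(C)=C/C(=O)N1[C@@H](Cc2ccccc2)COC1=O
F6 | step 10 | tert-butyl (2E,4Z,10E)-12-[(4S)-4-benzyl-2-oxo-1,3-oxazolidin-3-yl]-4-(tert-butyldimethylsilyloxy)-6,6,10-trimethyl-12-oxododeca-2,4,10-trienoate | O=C(N1[C@@H](Cc2ccccc2)COC1=O)/C=C(\C)CCCC(C)(C)/C=C(O[Si](C)(C)C(C)(C)C)/C=C/C(=O)OC(C)(C)C
F7 | step 10 | cycloadduct 20 bearing the (4S)-4-benzyl-2-oxo-1,3-oxazolidin-3-yl imide | CC(C)(C)[Si](C)(C)OC1=C[C@H](C(=O)OC(C)(C)C)[C@H](C(=O)N3[C@@H](Cc4ccccc4)COC3=O)[C@@]2(C)CCCC(C)(C)[C@H]12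
F8 | step 14 | di-tert-butyl (1S,2S,4R,4aS,8aS)-4-(bromoacetoxy)-5,5,8a-trimethyldecahydronaphthalene-1,2-dicarboxylate | O=C(CBr)O[C@@H]1C[C@H](C(=O)OC(C)(C)C)[C@H](C(=O)OC(C)(C)C)[C@@]2(C)CCCC(C)(C)[C@H]12
F9 | step 14 | di-tert-butyl (1S,2S,4R,4aS,8aS)-4-[(diethoxyphosphoryl)acetoxy]-5,5,8a-trimethyldecahydronaphthalene-1,2-dicarboxylate | CCOP(=O)(OCC)CC(=O)O[C@@H]1C[C@H](C(=O)OC(C)(C)C)[C@H](C(=O)OC(C)(C)C)[C@@]2(C)CCCC(C)(C)[C@H]12
F10 | step 11 | S-ethyl thioester of the C11 acid, silyl enol ether and C12 tert-butyl ester intact | CC(C)(C)[Si](C)(C)OC1=C[C@H](C(=O)OC(C)(C)C)[C@H](C(=O)SCC)[C@@]2(C)CCCC(C)(C)[C@H]12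
F11 | step 11 | (1S,2S,4aS,8aS)-2-(tert-butoxycarbonyl)-4-(tert-butyldimethylsilyloxy)-5,5,8a-trimethyl-1,2,4a,5,6,7,8,8a-octahydronaphthalene-1-carboxylic acid | CC(C)(C)[Si](C)(C)OC1=C[C@H](C(=O)OC(C)(C)C)[C@H](C(=O)O)[C@@]2(C)CCCC(C)(C)[C@H]12
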